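Slowness is what the late ochre readings show, and your hunch extends that slow rise over the hours. Don't; follow the ratio of isomer of the product A to target.

- ochre: substrate 0.45 M; run made earlier
- flask: substrate 0.30 M; time 8.0 h

ochre run (percent of the substrate charged)

| time / min | isomer of the product A / % | target / % |
|---|---|---|
| 4.00 | 7.4 | 12.8 |
| 8.00 | 12.3 | 12.9 |
| 15.0 | 15.2 | 13.1 |
| 25.0 | 15.5 | 13.7 |
| 50.0 | 16.1 | 14.4 |

(readings scatter by 0.5 percentage points)

- steps that have been proposed: isomer of the product A <-> isomer of the product B; target <-> isomer of the product A; target <-> isomer of the product C; substrate <-> target; isomer of the product B <-> substrate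

- ratio of isomer of the product A to target at 15 s
- ratio of isomer of the product A to target at 12 min
- ratio of isomer of the product A to target at 8.0 h

1. Treat every proposed step as one molecule turning into one, so percentages carry from the ochre run at 0.45 M to the flask at 0.30 M.

2. Work with the fraction left. In the ochre run, isomer of the product A still lacks 0.540 of its last reading at 4.00 min and 0.236 at 8.00 min, so that fraction halves every 3.35 min.

3. At 12 min this leaves 0.103. With target read at 13.1%, expect a ratio of 1.10.

4. Compare the late readings: the ratio is 1.13 at 25.0 min and 1.12 at 50.0 min, although both amounts rose, each with a scatter of 0.5 percentage points. Name this the standing ratio, the isomer of the product A per target once the two rise together.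

5. Note that 8.0 h is far longer than that half-life, about 143 halvings. Commit to the standing ratio for the flask at 8.0 h: thermodynamic control. The readings begin too late to give a figure for 15 s.

6. Set this beside the forecast, which gives 0.03, 1.08 and 0.55, with the late rise “probably by slow leakage from the B pool”.

The flask gives 0.0236, 0.993 and 1.10.

    isomer of the product A ⇌ isomer of the product B (K = 2.80, k = 7.90 × 10⁻⁴ s⁻¹)
    target ⇌ isomer of the product A (K = 1.10, k = 0.00140 s⁻¹)
    target ⇌ isomer of the product C (K = 1.70, k = 0.00760 s⁻¹)
    substrate ⇌ target (K = 31.0, k = 0.100 s⁻¹)
    isomer of the product B ⇌ substrate (k = 0.00190 s⁻¹)

At 8.0 h the flask stands at 1.10, beside the standing ratio of 1.12 read from the ochre run, and the neighbour charged with 1.2 M gives 1.10. A tenfold time changes the flask's ratio by nothing. At 15 s the flask is still far below that standing ratio, at 0.0236, and part of the reason it stands even that high is the turning of target into isomer of the product A, both ways: the same flask without that step gives 0.00656 at that moment.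

All runs are calculated from invented constants; noise was put on by code.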